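## Structural features

The target is an achiral 2-arylbenzofuran. Ring A (C3a to C7a) is fused to a furan ring (O1, C2, C3) that carries a methoxy group at C3 and is joined through C2–C1' to ring B. Ring A has a free phenol at C6 and a prenyl (3-methylbut-2-en-1-yl) chain on the neighbouring C5. Ring B has OH at C3' and OMe at C4'. There is no stereocentre, and the one alkene ends in two identical methyl groups, so no configuration has to be set. The stereocentres that appear in the ring B intermediates are transient and need no control. The fragile parts are the prenyl group (acid closes it onto the ortho phenol; electrophiles, oxidants and hydrogenation attack it), the electron-rich 3-methoxyfuran enol ether and the two phenols. The real difficulty is regiochemical: the two oxygens of ring B must be differentiated, the prenyl group must sit next to the C6 oxygen, and the C3 enol must end as its methyl ether, all under conditions the prenyl group survives. The key step exploits the fact that ring B is one oxidation level above a 3-aryl-6-methoxycyclohex-2-enone: the enone carbonyl carbon is C3', its methoxy-bearing α-carbon is C4' and the β-carbon is C1'. The annulation was checked atom by atom against the target and maps correctly; the ring closure is a 6-(enolendo)-exo-trig aldol addition.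

## Logic of the disconnections

20 ⇒ 19. Only the O–CH2 bond of the acetal on the C6 oxygen is cut. The C6 oxygen must be masked through every base-mediated step, where a free phenoxide would add to the enone or quench the organomagnesium reagents. No skeletal simplification results. The forward step must use acid mild enough that the freed phenol does not add to the prenyl alkene.

19 ⇒ 17. Ring B is taken back one oxidation level and an ester carbon is put back on C4'. This turns the differentiated catechol monoether into an enone whose carbonyl (C3') and α-methoxy carbon (C4') have separate origins. The forward step must create an enolate only at C4' and dehydrogenate C4'–C5' without strong base, selenium or oxidant, because of the prenyl group. An allyl ester at C4' allows this with zerovalent palladium in one operation, so the allyl ester is carried in place of a methyl ester.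

17 ⇒ 11 + 14. The C4'–C5' bond (Michael) and the C1'–C2' bond (aldol condensation) are cut. Ring B disappears and the molecule divides into the complete benzofuran part and a four-carbon keto ester. The forward step needs Michael addition through the methine of 14 and aldol closure through its methyl group onto a deactivated aryl ketone.

14 ⇒ 13 ⇒ 12. The C–OMe bond is cut (O–H insertion of a carbenoid), then the diazo group is removed (diazo transfer). This leads to a commercial acetoacetate. The forward insertion must outrun attack of the carbenoid on the allyl group.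

11 ⇒ 10. The acyl–vinyl C–C bond is cut. The forward step needs a single addition of the vinyl nucleophile and a quench that keeps the liberated amine from adding to the enone; 11 is used at once.

10 ⇒ 8 + 9. The C5–CH2 bond of the prenyl group is cut. The bromide in 8 is placed by simple arene chemistry. The forward coupling must deliver the linear (α) isomer. It is run on the amide and not on an ester because the α-selective conditions use hydroxide.

8 ⇒ 7 ⇒ 6. The amide C–N bond and then the O–CH3 bond at C3 are cut. The forward methylation must go on oxygen and not on C2.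

6 ⇒ 5 ⇒ 3 + 4. The C2–C3 bond (Dieckmann) and then the O1–CH2 bond (ether formation) are cut. The furan ring is removed and a salicylate remains. Only one enolisable position exists in 5, so the ring closure has no regiochemical choice.

3 ⇒ 2 ⇒ 1. The acetal O–CH2 bond and then the C5–Br bond are cut. The forward steps rely on the chelated C2 hydroxyl being unreactive and on C5 being the most accessible activated position.

## Other disconnections considered

Alternative 1: The cut goes through the furan ring at O1–C7a and C3–C3a. Ring A comes from the silylaryl triflate A2, and C2, C3 and ring B come from the mandelate ester A3. In the forward step CsF would release the aryne A4 from A2. The alkoxide of A3 would add to C7a, distal to chlorine, and the aryl anion at C3a, stabilised by the adjacent C–Cl bond, would close onto the ester carbonyl to give the benzofuranone A1.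
- In its favour: ring B arrives finished with its oxygens already differentiated, so no aromatisation is needed. On this point it is better than the chosen plan. One step forms a C–O and a C–C bond, so its convergence at the key step is equal or better.
- Against it: the regiochemistry of the aryne depends on a chlorine that is not in the target. That chlorine would have to be removed reductively from an electron-rich arene without touching the prenyl alkene. A1 is a ketone with an acidic, easily oxidised C2–H; converting it to the 3-methoxybenzofuran is an O- versus C-methylation problem at a doubly activated benzylic carbon. A2 is a pentasubstituted benzene with silyl, triflate, chloro, prenyl and acetal groups in sequence and would itself need a long preparation. Two acetal cleavages next to the prenyl group remain.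
- Comparison: structurally it builds the heterocycle where the chosen plan builds ring B. Mechanistically it relies on a substituent-directed aryne addition where the chosen plan has a substrate-dictated enolate sequence. In step economy the gain at the key step is expected to be lost to the preparation of A2 and to dechlorination.

Alternative 2: The cut removes C5 and C6 from ring A (bonds C4–C5 and C6–C7). In the forward step the formyl acid A6 would be cyclodehydrated with acetic anhydride to the furopyranone A7. A7 would add the silyl ynol ether A8 across C4 and C7 and lose carbon dioxide to give the bis-silyl ether A5.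
- In its favour: A5 is one fluoride treatment from the target, so the prenyl group never meets acid. This end game is better than the chosen one. The prenyl group comes in with A8, so no allyl cross-coupling regiochemistry arises; this is also better.
- Against it: the orientation of the cycloaddition depends on the polarisation of a transient quinodimethane-type diene that also carries two donor oxygens. The wrong orientation would give the 6-prenyl-5-silyloxy isomer. A8 is sensitive to acid and acylating agents but must survive hot acetic anhydride. A6 is a tetrasubstituted furan whose preparation is likely to exceed the whole front half of the chosen route.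
- Comparison: structurally it assembles ring A where the chosen plan assembles ring B. Mechanistically a cycloaddition and cycloreversion replace ionic enolate steps. In step economy it is better after the key step and worse before it, with the main uncertainty in the key step itself.

Alternative 3: The cut is the C5–C6 bond of ring A. Photolysis of the diazo ketone A10 would trigger a Wolff rearrangement to the furylketene A11. Its ketene, the furan C3a–C7a double bond and the (E)-alkenyl chain form a triene that would close by six-electron electrocyclisation. Tautomerisation would give the silyl ether A9 with the C6 phenol free.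
- In its favour: the ring closure is intramolecular, so the positions of OH and prenyl on ring A are unambiguous. This is better than the chosen plan, which relies on bromination and coupling selectivity. Ring A needs no protecting group and the last step is a fluoride desilylation, which is again better.
- Against it: A10 needs a tetrasubstituted furan with a diazoacetyl group next to a skipped dienyl chain. Ultraviolet light on a 1,4-diene attached to an electron-rich arylfuran invites alkene isomerisation and di-π-methane-type rearrangement. A carbene-like pathway could cyclopropanate the neighbouring alkene instead of rearranging. The ketene could be intercepted before it cyclises.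
- Comparison: structurally it also builds ring A last. Mechanistically it is photochemical and pericyclic with few ways to adjust it, while the chosen plan uses thermal ionic steps. In step economy it equals the chosen plan after the key step but is longer before it.

Key step: step 10

Assumption: prenyl is taken as 3-methylbut-2-en-1-yl, and the O-alkyl group of the keto ester is treated as a spectator, so the allyl ester replaces the methyl ester; the carbon skeleton and the bonds formed in the annulation are unchanged.

## Route

Step 1
Reactants: 1 methyl 2,4-dihydroxybenzoate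
Product: 2 methyl 5-bromo-2,4-dihydroxybenzoate
Conditions: Br2 (1.0 equiv, slow addition), AcOH, 15 °C to rt
Reagents that add atoms: bromine, BrBr
Why: Electrophilic aromatic bromination; C5 is para to the C2 hydroxyl, ortho to the C4 hydroxyl and less hindered than C3 between the two oxygens, so one equivalent should brominate there.

Step 2
Reactants: 2 methyl 5-bromo-2,4-dihydroxybenzoate
Product: 3 methyl 5-bromo-2-hydroxy-4-(methoxymethoxy)benzoate
Conditions: MOMCl (1.1 equiv), K2CO3, acetone, 0 °C to rt
Reagents that add atoms: chloromethyl methyl ether, COCCl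
Why: Williamson-type O-alkylation; the C2 hydroxyl is hydrogen-bonded to the ester carbonyl and much less nucleophilic, so the C4 phenoxide should react selectively.

Step 3
Reactants: 3 methyl 5-bromo-2-hydroxy-4-(methoxymethoxy)benzoate; 4 methyl bromoacetate
Product: 6 methyl 5-bromo-3-hydroxy-6-(methoxymethoxy)-1-benzofuran-2-carboxylate, via aryloxyacetate diester 5 (not isolated)
Conditions: K2CO3, DMF, 60 °C; filter; t-BuOK, THF, 0 °C to rt; AcOH quench
Reagents that add atoms: none
Why: Williamson etherification of the remaining phenol, then Dieckmann condensation: the only enolisable position of 5 attacks the neighbouring benzoate (5-exo-trig) and the product is held as its aromatic enolate, which drives the closure.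

Step 4
Reactants: 6 methyl 5-bromo-3-hydroxy-6-(methoxymethoxy)-1-benzofuran-2-carboxylate
Product: 7 methyl 5-bromo-3-methoxy-6-(methoxymethoxy)-1-benzofuran-2-carboxylate
Conditions: Me2SO4, K2CO3, acetone, reflux
Reagents that add atoms: dimethyl sulfate, COS(=O)(=O)OC
Why: O-Methylation of the enol of a β-keto ester; the hard electrophile and retention of benzofuran aromaticity favour attack at oxygen over C2.

Step 5
Reactants: 7 methyl 5-bromo-3-methoxy-6-(methoxymethoxy)-1-benzofuran-2-carboxylate
Product: 8 5-bromo-N,3-dimethoxy-6-(methoxymethoxy)-N-methyl-1-benzofuran-2-carboxamide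
Conditions: MeNHOMe·HCl (1.5 equiv), i-PrMgCl (3.0 equiv), THF, −20 °C to 0 °C
Reagents that add atoms: N,O-dimethylhydroxylamine hydrochloride, CNOC.Cl
Why: Weinreb amide formation from the ester with the magnesium amide made in the flask; the aryl bromide should not exchange at this temperature, and the amide is made now so that the hydroxide-based coupling of step 6 does not meet a methyl ester.

Step 6
Reactants: 8 5-bromo-N,3-dimethoxy-6-(methoxymethoxy)-N-methyl-1-benzofuran-2-carboxamide; 9 4,4,5,5-tetramethyl-2-(3-methylbut-2-en-1-yl)-1,3,2-dioxaborolane
Product: 10 N,3-dimethoxy-6-(methoxymethoxy)-N-methyl-5-(3-methylbut-2-en-1-yl)-1-benzofuran-2-carboxamide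
Conditions: 9 (1.5 equiv), PdCl2(IPent)(3-chloropyridine) (2 mol %; IPent = 1,3-bis[2,6-di(pentan-3-yl)phenyl]imidazol-2-ylidene), aq KOH, THF, 70 °C
Reagents that add atoms: none
Why: Suzuki–Miyaura coupling of an aryl bromide with a 3,3-disubstituted allylboronate; the very bulky carbene ligand is the known way to obtain reductive elimination at the unsubstituted allyl terminus, which gives the linear prenyl arene and not the reverse-prenyl isomer.

Step 7
Reactants: 10 N,3-dimethoxy-6-(methoxymethoxy)-N-methyl-5-(3-methylbut-2-en-1-yl)-1-benzofuran-2-carboxamide
Product: 11 1-[3-methoxy-6-(methoxymethoxy)-5-(3-methylbut-2-en-1-yl)-1-benzofuran-2-yl]prop-2-en-1-one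
Conditions: vinylmagnesium bromide (1.5 equiv), THF, −20 °C to 0 °C; inverse quench into cold aq KHSO4; trace BHT, used at once
Reagents that add atoms: vinylmagnesium bromide, C=C[Mg]Br
Why: Weinreb ketone synthesis; the chelated tetrahedral intermediate prevents a second addition, and the acidic inverse quench protonates the released amine so that it should not add to the new enone.

Step 8
Reactants: 12 prop-2-en-1-yl 3-oxobutanoate (allyl acetoacetate)
Product: 13 prop-2-en-1-yl 2-diazo-3-oxobutanoate
Conditions: 4-acetamidobenzenesulfonyl azide (1.1 equiv), Et3N, MeCN, 0 °C to rt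
Reagents that add atoms: 4-acetamidobenzenesulfonyl azide, CC(=O)Nc1ccc(cc1)S(=O)(=O)N=[N+]=[N-]
Why: Regitz diazo transfer to the activated methylene of a β-keto ester.

Step 9
Reactants: 13 prop-2-en-1-yl 2-diazo-3-oxobutanoate
Product: 14 prop-2-en-1-yl 2-methoxy-3-oxobutanoate (racemic, configurationally labile)
Conditions: Rh2(OAc)4 (1 mol %), MeOH (10 equiv), CH2Cl2, 40 °C
Reagents that add atoms: methanol, CO
Why: Dirhodium carbenoid O–H insertion into methanol; the large excess of alcohol should outrun intramolecular cyclopropanation of the allyl group.

Step 10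
Reactants: 11 1-[3-methoxy-6-(methoxymethoxy)-5-(3-methylbut-2-en-1-yl)-1-benzofuran-2-yl]prop-2-en-1-one; 14 prop-2-en-1-yl 2-methoxy-3-oxobutanoate
Product: 17 racemic prop-2-en-1-yl 1-methoxy-4-[3-methoxy-6-(methoxymethoxy)-5-(3-methylbut-2-en-1-yl)-1-benzofuran-2-yl]-2-oxocyclohex-3-ene-1-carboxylate, via Michael adduct 15 (not isolated), via ketol 16 (not isolated)
Conditions: 14 (1.2 equiv), t-BuOK (0.2 equiv), t-BuOH/THF, 0 °C; then t-BuOK (1.0 equiv), 4 Å molecular sieves, rt to 50 °C; AcOH quench
Reagents that add atoms: none
Why: Catalytic alkoxide deprotonates 14 at its only doubly activated carbon, and this enolate adds 1,4 to the unsubstituted terminus of the enone in 11 to give 15, forming the C4'–C5' bond and a quaternary carbon. With a full equivalent of base the acetyl methyl group of 15 enolises reversibly and attacks the benzofuranyl ketone in a 6-(enolendo)-exo-trig aldol addition to give ketol 16 (C1'–C2' bond); E1cB loss of water then gives enone 17, whose conjugation with the benzofuran pulls the equilibria forward. The closest known reaction is the Robinson annulation of aryl vinyl ketones or their Mannich bases with acetoacetates, which gives 3-arylcyclohex-2-enones by the same Michael-then-aldol order. The regiochemistry is set by the substrate: the methine is far more acidic than any other C–H, the quaternary carbon formed in the Michael step cannot enolise, and the only other enolate, at the CH2 next to the aryl ketone, could close only a four-membered ring. The one new stereocentre of 17, the quaternary carbon that becomes C4', forms without control as a racemate, which does not matter because it becomes an sp2 carbon in step 11. A hindered alkoxide and molecular sieves are chosen so that retro-Claisen deacetylation of 15 and transesterification or saponification of the allyl ester should not compete. The acetal, the prenyl group and the furan enol ether are inert to these conditions.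

Step 11
Reactants: 17 racemic prop-2-en-1-yl 1-methoxy-4-[3-methoxy-6-(methoxymethoxy)-5-(3-methylbut-2-en-1-yl)-1-benzofuran-2-yl]-2-oxocyclohex-3-ene-1-carboxylate
Product: 19 2-methoxy-5-[3-methoxy-6-(methoxymethoxy)-5-(3-methylbut-2-en-1-yl)-1-benzofuran-2-yl]phenol, via cross-conjugated dienone 18 (not isolated)
Conditions: Pd(OAc)2 (5 mol %), dppe (5 mol %), MeCN (0.02 M), 80 °C
Reagents that add atoms: none
Why: Tsuji-type decarboxylation–dehydrogenation of an allyl β-keto ester: zerovalent palladium ionises the allyl ester, loss of CO2 gives a palladium enolate located only at the methoxy-bearing carbon, β-hydride elimination towards the ring CH2 gives dienone 18, which tautomerises to the phenol, and the allyl hydride collapses to propene; MeCN, a 1:1 ligand ratio and high dilution favour β-hydride elimination over allylation or protonation of the enolate.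

Step 12
Reactants: 19 2-methoxy-5-[3-methoxy-6-(methoxymethoxy)-5-(3-methylbut-2-en-1-yl)-1-benzofuran-2-yl]phenol
Product: 20 2-(3-hydroxy-4-methoxyphenyl)-3-methoxy-5-(3-methylbut-2-en-1-yl)-1-benzofuran-6-ol
Conditions: aq HCl (3 M), MeOH, rt to 40 °C, stopped at full conversion
Reagents that add atoms: none
Why: Acid-catalysed acetal exchange of the methoxymethyl ether with methanol; the aryl acetal ionises under conditions much milder than those needed to protonate the trisubstituted alkene, so the prenyl phenol should survive.

## Compound list

1 | methyl 2,4-dihydroxybenzoate | COC(=O)c1ccc(O)cc1O | starting material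
2 | methyl 5-bromo-2,4-dihydroxybenzoate | COC(=O)c1cc(Br)c(O)cc1O | intermediate
3 | methyl 5-bromo-2-hydroxy-4-(methoxymethoxy)benzoate | COCOc1cc(O)c(C(=O)OC)cc1Br | intermediate
4 | methyl bromoacetate | COC(=O)CBr | starting material
5 | methyl 5-bromo-2-(2-methoxy-2-oxoethoxy)-4-(methoxymethoxy)benzoate | COCOc1cc(OCC(=O)OC)c(C(=O)OC)cc1Br | intermediate
6 | methyl 5-bromo-3-hydroxy-6-(methoxymethoxy)-1-benzofuran-2-carboxylate | COCOc1cc2oc(C(=O)OC)c(O)c2cc1Br | intermediate
7 | methyl 5-bromo-3-methoxy-6-(methoxymethoxy)-1-benzofuran-2-carboxylate | COCOc1cc2oc(C(=O)OC)c(OC)c2cc1Br | intermediate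
8 | 5-bromo-N,3-dimethoxy-6-(methoxymethoxy)-N-methyl-1-benzofuran-2-carboxamide | COCOc1cc2oc(C(=O)N(C)OC)c(OC)c2cc1Br | intermediate
9 | 4,4,5,5-tetramethyl-2-(3-methylbut-2-en-1-yl)-1,3,2-dioxaborolane (prenylboronic acid pinacol ester) | CC(C)=CCB1OC(C)(C)C(C)(C)O1 | starting material
10 | N,3-dimethoxy-6-(methoxymethoxy)-N-methyl-5-(3-methylbut-2-en-1-yl)-1-benzofuran-2-carboxamide | COCOc1cc2oc(C(=O)N(C)OC)c(OC)c2cc1CC=C(C)C | intermediate
11 | 1-[3-methoxy-6-(methoxymethoxy)-5-(3-methylbut-2-en-1-yl)-1-benzofuran-2-yl]prop-2-en-1-one | C=CC(=O)c1oc2cc(OCOC)c(CC=C(C)C)cc2c1OC | intermediate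
12 | prop-2-en-1-yl 3-oxobutanoate (allyl acetoacetate) | CC(=O)CC(=O)OCC=C | starting material
13 | prop-2-en-1-yl 2-diazo-3-oxobutanoate | CC(=O)C(=[N+]=[N-])C(=O)OCC=C | intermediate
14 | prop-2-en-1-yl 2-methoxy-3-oxobutanoate (racemic) | COC(C(C)=O)C(=O)OCC=C | intermediate
15 | racemic prop-2-en-1-yl 2-acetyl-2-methoxy-5-[3-methoxy-6-(methoxymethoxy)-5-(3-methylbut-2-en-1-yl)-1-benzofuran-2-yl]-5-oxopentanoate | C=CCOC(=O)C(OC)(C(C)=O)CCC(=O)c1oc2cc(OCOC)c(CC=C(C)C)cc2c1OC | intermediate
16 | prop-2-en-1-yl 4-hydroxy-1-methoxy-4-[3-methoxy-6-(methoxymethoxy)-5-(3-methylbut-2-en-1-yl)-1-benzofuran-2-yl]-2-oxocyclohexane-1-carboxylate (racemic, both diastereomers) | C=CCOC(=O)C1(OC)CCC(O)(c2oc3cc(OCOC)c(CC=C(C)C)cc3c2OC)CC1=O | intermediate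
17 | racemic prop-2-en-1-yl 1-methoxy-4-[3-methoxy-6-(methoxymethoxy)-5-(3-methylbut-2-en-1-yl)-1-benzofuran-2-yl]-2-oxocyclohex-3-ene-1-carboxylate | C=CCOC(=O)C1(OC)CCC(c2oc3cc(OCOC)c(CC=C(C)C)cc3c2OC)=CC1=O | intermediate
18 | 6-methoxy-3-[3-methoxy-6-(methoxymethoxy)-5-(3-methylbut-2-en-1-yl)-1-benzofuran-2-yl]cyclohexa-2,5-dien-1-one | COC1=CCC(c2oc3cc(OCOC)c(CC=C(C)C)cc3c2OC)=CC1=O | intermediate
19 | 2-methoxy-5-[3-methoxy-6-(methoxymethoxy)-5-(3-methylbut-2-en-1-yl)-1-benzofuran-2-yl]phenol | COc1ccc(-c2oc3cc(OCOC)c(CC=C(C)C)cc3c2OC)cc1O | intermediate
20 | 2-(3-hydroxy-4-methoxyphenyl)-3-methoxy-5-(3-methylbut-2-en-1-yl)-1-benzofuran-6-ol | COc1ccc(-c2oc3cc(O)c(CC=C(C)C)cc3c2OC)cc1O | target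

## Step count and least certain steps

Total step count: 12. Longest linear sequence: 10 steps (steps 1 to 7, then 10, 11 and 12, from 1). Steps 8 and 9 form a two-step side branch to 14.

Step 10 (key step). The most likely failure is a stall after the Michael addition. The benzofuranyl ketone is conjugated with the C3 methoxy group and the ring oxygen, so it is a poor aldol acceptor. The open-chain diketone could then revert by retro-Michael reaction, the enone could oligomerise, or the β-keto ester could be cleaved by adventitious hydroxide. The fallback gives up building ring B and joins a finished ring B by cross-coupling. It sets out from 10. Hydrolysis (KOH, EtOH/H2O, 80 °C) would give 3-methoxy-6-(methoxymethoxy)-5-(3-methylbut-2-en-1-yl)-1-benzofuran-2-carboxylic acid F1. Silver-catalysed protodecarboxylation (Ag2CO3, AcOH, DMSO, 120 °C) would give 3-methoxy-6-(methoxymethoxy)-5-(3-methylbut-2-en-1-yl)-1-benzofuran F2. Lithiation at C2 (n-BuLi, THF, −78 °C), the most acidic position and further activated by the C3 methoxy group, followed by 2-isopropoxy-4,4,5,5-tetramethyl-1,3,2-dioxaborolane would give 2-[3-methoxy-6-(methoxymethoxy)-5-(3-methylbut-2-en-1-yl)-1-benzofuran-2-yl]-4,4,5,5-tetramethyl-1,3,2-dioxaborolane F3. Suzuki–Miyaura coupling of F3 with commercial 5-bromo-2-methoxyphenol (PdCl2(dppf), K3PO4, dioxane/H2O, 80 °C) comes back to the route at 19.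

Step 11. The palladium enolate may be protonated by phenol already formed, or allylated at carbon, instead of undergoing β-hydride elimination. The phenoxide may also be O-allylated. All of these are bimolecular or recombination paths that compete more as the product accumulates. The fallback separates the two events and sets out from 17. Decarboxylative protonation (Pd(OAc)2, PPh3, HCO2H, Et3N, THF, rt) would give racemic 6-methoxy-3-[3-methoxy-6-(methoxymethoxy)-5-(3-methylbut-2-en-1-yl)-1-benzofuran-2-yl]cyclohex-2-en-1-one F4. Kinetic deprotonation at the methoxy-bearing carbon and silylation (LDA, TMSCl, THF, −78 °C) would give {[2-methoxy-5-(3-methoxy-6-(methoxymethoxy)-5-(3-methylbut-2-en-1-yl)-1-benzofuran-2-yl)cyclohexa-1,5-dien-1-yl]oxy}trimethylsilane F5. Saegusa–Ito oxidation (Pd(OAc)2, MeCN, rt) would then pass through 18 and come back to the route at 19.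

Step 6. Coupling through the substituted allyl terminus would give the reverse-prenyl isomer, and hot aqueous hydroxide could slowly hydrolyse the amide. The fallback removes the regiochemical question and sets out from 8. Coupling with allylboronic acid pinacol ester (PdCl2(dppf), CsF, THF, 65 °C) would give N,3-dimethoxy-6-(methoxymethoxy)-N-methyl-5-(prop-2-en-1-yl)-1-benzofuran-2-carboxamide F6. Cross-metathesis with excess 2-methylbut-2-ene (second-generation Grubbs catalyst, RuCl2(=CHPh)(PCy3)(H2IMes), CH2Cl2, rt) comes back to the route at 10.

Step 7. The liberated N,O-dimethylhydroxylamine may add to the enone during the quench, and the aryl vinyl ketone may oligomerise on concentration. The fallback replaces the free enone by a latent one and sets out from 10. MeMgBr (THF, 0 °C) would give 1-[3-methoxy-6-(methoxymethoxy)-5-(3-methylbut-2-en-1-yl)-1-benzofuran-2-yl]ethan-1-one F7. Enolisation (LiHMDS, THF, −78 °C) and trapping with dimethylmethyleneiminium iodide would give 3-(dimethylamino)-1-[3-methoxy-6-(methoxymethoxy)-5-(3-methylbut-2-en-1-yl)-1-benzofuran-2-yl]propan-1-one F8. F8 would be charged into step 10 in place of the enone; under the alkoxide conditions it loses dimethylamine and comes back to the route at 11, formed in the flask.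

Step 12. Acid may add the freed C6 phenol across the neighbouring prenyl alkene (ring closure to a dimethylchroman) or hydrate the alkene if the acetal cleavage is slow. The fallback avoids Brønsted acid and sets out from 19. TMSOTf and 2,2'-bipyridyl (CH2Cl2, 0 °C) would convert the aryl acetal into a silyl ether and silylate the free phenol, giving trimethyl{[3-methoxy-2-(4-methoxy-3-trimethylsilyloxyphenyl)-5-(3-methylbut-2-en-1-yl)-1-benzofuran-6-yl]oxy}silane F9. Neutral hydrolysis (H2O, or K2CO3 in MeOH, rt) comes back to the route at 20.

## Further compounds

F1 | step 10 | 3-methoxy-6-(methoxymethoxy)-5-(3-methylbut-2-en-1-yl)-1-benzofuran-2-carboxylic acid | COCOc1cc2oc(C(=O)O)c(OC)c2cc1CC=C(C)C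
F2 | step 10 | 3-methoxy-6-(methoxymethoxy)-5-(3-methylbut-2-en-1-yl)-1-benzofuran | COCOc1cc2occ(OC)c2cc1CC=C(C)C
F3 | step 10 | 2-[3-methoxy-6-(methoxymethoxy)-5-(3-methylbut-2-en-1-yl)-1-benzofuran-2-yl]-4,4,5,5-tetramethyl-1,3,2-dioxaborolane | COCOc1cc2oc(B3OC(C)(C)C(C)(C)O3)c(OC)c2cc1CC=C(C)C
F4 | step 11 | racemic 6-methoxy-3-[3-methoxy-6-(methoxymethoxy)-5-(3-methylbut-2-en-1-yl)-1-benzofuran-2-yl]cyclohex-2-en-1-one | COC1CCC(c2oc3cc(OCOC)c(CC=C(C)C)cc3c2OC)=CC1=O
F5 | step 11 | {[2-methoxy-5-(3-methoxy-6-(methoxymethoxy)-5-(3-methylbut-2-en-1-yl)-1-benzofuran-2-yl)cyclohexa-1,5-dien-1-yl]oxy}trimethylsilane | COC1=C(O[Si](C)(C)C)C=C(c2oc3cc(OCOC)c(CC=C(C)C)cc3c2OC)CC1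
F6 | step 6 | N,3-dimethoxy-6-(methoxymethoxy)-N-methyl-5-(prop-2-en-1-yl)-1-benzofuran-2-carboxamide | C=CCc1cc2c(OC)c(C(=O)N(C)OC)oc2cc1OCOC
F7 | step 7 | 1-[3-methoxy-6-(methoxymethoxy)-5-(3-methylbut-2-en-1-yl)-1-benzofuran-2-yl]ethan-1-one | CC(=O)c1oc2cc(OCOC)c(CC=C(C)C)cc2c1OC
F8 | step 7 | 3-(dimethylamino)-1-[3-methoxy-6-(methoxymethoxy)-5-(3-methylbut-2-en-1-yl)-1-benzofuran-2-yl]propan-1-one | CN(C)CCC(=O)c1oc2cc(OCOC)c(CC=C(C)C)cc2c1OC
F9 | step 12 | trimethyl{[3-methoxy-2-(4-methoxy-3-trimethylsilyloxyphenyl)-5-(3-methylbut-2-en-1-yl)-1-benzofuran-6-yl]oxy}silane | COc1ccc(-c2oc3cc(O[Si](C)(C)C)c(CC=C(C)C)cc3c2OC)cc1O[Si](C)(C)C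
A1 | alternative 1 | racemic 4-chloro-2-[4-methoxy-3-(methoxymethoxy)phenyl]-6-(methoxymethoxy)-5-(3-methylbut-2-en-1-yl)-1-benzofuran-3(2H)-one | O=C1C(c2ccc(OC)c(OCOC)c2)Oc2cc(OCOC)c(CC=C(C)C)c(Cl)c21
A2 | alternative 1 | 3-chloro-5-(methoxymethoxy)-4-(3-methylbut-2-en-1-yl)-2-(trimethylsilyl)phenyl trifluoromethanesulfonate | C[Si](C)(C)c1c(OS(=O)(=O)C(F)(F)F)cc(OCOC)c(CC=C(C)C)c1Cl
A3 | alternative 1 | racemic methyl 2-hydroxy-2-[4-methoxy-3-(methoxymethoxy)phenyl]acetate | COC(=O)C(O)c1ccc(OC)c(OCOC)c1
A4 | alternative 1 | 3-chloro-5-(methoxymethoxy)-4-(3-methylbut-2-en-1-yl)-1,2-didehydrobenzene | ClC1=C(CC=C(C)C)C(OCOC)=CC#C1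
A5 | alternative 2 | bis(triisopropylsilyl) ether of the target | COc1ccc(-c2oc3cc(O[Si](C(C)C)(C(C)C)C(C)C)c(CC=C(C)C)cc3c2OC)cc1O[Si](C(C)C)(C(C)C)C(C)C
A6 | alternative 2 | 2-{3-formyl-4-methoxy-5-[4-methoxy-3-(triisopropylsilyloxy)phenyl]furan-2-yl}acetic acid | OC(=O)Cc1oc(-c2ccc(OC)c(O[Si](C(C)C)(C(C)C)C(C)C)c2)c(OC)c1C=O
A7 | alternative 2 | 3-methoxy-2-[4-methoxy-3-(triisopropylsilyloxy)phenyl]-6H-furo[3,2-c]pyran-6-one | COc1ccc(cc1O[Si](C(C)C)(C(C)C)C(C)C)C1=C(OC)C2=COC(=O)C=C2O1
A8 | alternative 2 | triisopropyl[(5-methylhex-4-en-1-yn-1-yl)oxy]silane | CC(C)=CCC#CO[Si](C(C)C)(C(C)C)C(C)C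
A9 | alternative 3 | ring B tert-butyldimethylsilyl ether of the target | COc1ccc(-c2oc3cc(O)c(CC=C(C)C)cc3c2OC)cc1O[Si](C)(C)C(C)(C)C
A10 | alternative 3 | 2-diazo-1-{4-methoxy-5-[4-methoxy-3-(tert-butyldimethylsilyloxy)phenyl]-3-[(1E)-5-methylhexa-1,4-dien-1-yl]furan-2-yl}ethan-1-one | [N-]=[N+]=CC(=O)c1oc(-c2ccc(OC)c(O[Si](C)(C)C(C)(C)C)c2)c(OC)c1/C=C/CC=C(C)C
A11 | alternative 3 | 2-{4-methoxy-5-[4-methoxy-3-(tert-butyldimethylsilyloxy)phenyl]-3-[(1E)-5-methylhexa-1,4-dien-1-yl]furan-2-yl}ethen-1-one | O=C=Cc1oc(-c2ccc(OC)c(O[Si](C)(C)C(C)(C)C)c2)c(OC)c1/C=C/CC=C(C)C
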